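**Plan**

1. Numbering used below: ring A is the hexasubstituted benzene, C1 (side-chain CH2), C2 (OH), C3 (aroyl), C4 (ring oxygen), C5 (ring CH2), C6 (OMe); ring B is the dihydrofuran; ring C is the 3-hydroxyphenyl group.
2. Retrosynthetic cuts, in order: the Si–O bonds and the C2–O–CH3 bond (demethylation next to the ketone); C3–C(=O) (aryllithium plus Weinreb amide); C5–CH2 of ring B (ring closure); C1–CH2 (Negishi coupling); C4–O–CH (Mitsunobu).
3. Forward: a 4-bromo-3,5-dimethoxyphenyl ether of a lactate-derived carbinol is alkylated at C1 and brominated at C5, ring B is closed, the last arene C–H (C3) is aroylated, and only the methoxy group beside the ketone is cleaved.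
4. Enabling feature: the CH3 of the O–CH(CH3)–C(CH3)2O unit on the C4 oxygen is 1,5-related to C5 (C5–C4–O–CH–CH3), so an aryl–palladium at C5 reaches a methyl C–H through a six-membered palladacycle that contracts to the five-membered ring B. The local twofold axis through C1 and C4 of ring A makes C3 and C5 equivalent until the closure, which removes every regiochemical choice.
5. Stereochemistry: the O–CH carbon of ring B (S) comes from ethyl (R)-lactate by Mitsunobu inversion and is not touched afterwards; the side-chain centre (R) comes from an Evans alkylation on the (S)-4-benzyloxazolidinone dienolate.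

Key step: step 12

**Route**

Step 1
Reactants: 1 2-bromo-1,3-dimethoxybenzene
Product: 3 4-bromo-3,5-dimethoxyphenol, via aryl pinacol boronate 2 (not isolated)
Conditions: [Ir(OMe)(cod)]2 (1.5 mol %), 4,4'-di-tert-butyl-2,2'-bipyridine (3 mol %), B2pin2 (1.0 equiv), THF, 80 °C; then Oxone (2KHSO5·KHSO4·K2SO4), acetone/H2O, rt
Reagents that add atoms: potassium peroxymonosulfate (active salt of Oxone), [K+].[O-]S(=O)(=O)OO
Why: One-pot iridium-catalysed C–H borylation/oxidation: the borylation is sterically controlled and takes the only C–H of 1 with no ortho substituent (para to Br, which is tolerated), and Oxone then oxidises the C–B bond to the phenol.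

Step 2
Reactants: 3 4-bromo-3,5-dimethoxyphenol; 4 ethyl (R)-lactate
Product: 5 ethyl (S)-2-(4-bromo-3,5-dimethoxyphenoxy)propanoate
Conditions: PPh3, DIAD, THF, 0 °C → rt
Reagents that add atoms: none
Why: Mitsunobu etherification of a phenol with an α-hydroxy ester is an SN2 displacement at the activated secondary carbon with inversion, so the (R)-carbinol of 4 becomes the (S)-aryl ether carbon that ends as the O–CH of ring B.

Step 3
Reactants: 5 ethyl (S)-2-(4-bromo-3,5-dimethoxyphenoxy)propanoate
Product: 6 (S)-3-(4-bromo-3,5-dimethoxyphenoxy)-2-methylbutan-2-ol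
Conditions: MeMgBr (3 equiv), THF, −78 → 0 °C; NH4Cl aq
Reagents that add atoms: methylmagnesium bromide, C[Mg]Br
Why: Double Grignard addition to the ester gives the tertiary carbinol; at low temperature addition outruns enolisation of the α-aryloxy carbonyl intermediates, so the stereocentre is kept, and the aryl bromide is inert to MeMgBr.

Step 4
Reactants: 6 (S)-3-(4-bromo-3,5-dimethoxyphenoxy)-2-methylbutan-2-ol
Product: 7 triethylsilyl ether of 6
Conditions: TESOTf, 2,6-lutidine, CH2Cl2, 0 °C
Reagents that add atoms: triethylsilyl trifluoromethanesulfonate, CC[Si](CC)(CC)OS(=O)(=O)C(F)(F)F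
Why: Silylation of a tertiary alcohol with a silyl triflate and a hindered base; the TES ether keeps this oxygen from binding palladium in step 12 and from quenching the organometallics of steps 10 and 15.

Step 5
Reactants: 8 (S)-4-benzyloxazolidin-2-one; 9 3-methylbut-2-enoyl chloride
Product: 11 (S)-4-benzyl-3-(3-methylbut-2-enoyl)oxazolidin-2-one, via lithium oxazolidinide 10 (not isolated)
Conditions: n-BuLi, THF, −78 °C; then 9, −78 → 0 °C
Reagents that add atoms: none
Why: Standard N-acylation of the lithiated oxazolidinone with an acid chloride at low temperature gives the Evans imide.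

Step 6
Reactants: 12 3-methylbut-3-en-1-ol
Product: 13 3-methylbut-3-en-1-yl trifluoromethanesulfonate
Conditions: Tf2O, 2,6-lutidine, CH2Cl2, −78 °C; cold solution used at once
Reagents that add atoms: trifluoromethanesulfonic anhydride, O=S(=O)(OS(=O)(=O)C(F)(F)F)C(F)(F)F
Why: O-sulfonylation of a primary alcohol with triflic anhydride; the triflate is chosen because an unactivated homoallylic iodide would alkylate an imide dienolate too slowly at −78 °C.

Step 7
Reactants: 11 (S)-4-benzyl-3-(3-methylbut-2-enoyl)oxazolidin-2-one; 13 3-methylbut-3-en-1-yl trifluoromethanesulfonate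
Product: 15 (S)-4-benzyl-3-[(S)-5-methyl-2-(prop-1-en-2-yl)hex-5-enoyl]oxazolidin-2-one, via sodium (Z)-dienolate 14 (not isolated)
Conditions: NaN(SiMe3)2 (1.05 equiv), THF, −78 °C; then 13, −78 → −45 °C; AcOH quench
Reagents that add atoms: none
Why: Evans asymmetric alkylation in its deconjugative form: γ-deprotonation gives the sodium-chelated (Z)-dienolate, which is alkylated at its α-carbon on the face opposite the benzyl group, setting the (S) centre and turning the former enoyl double bond into the isopropenyl group.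

Step 8
Reactants: 15 (S)-4-benzyl-3-[(S)-5-methyl-2-(prop-1-en-2-yl)hex-5-enoyl]oxazolidin-2-one
Product: 16 (S)-5-methyl-2-(prop-1-en-2-yl)hex-5-en-1-ol
Conditions: LiBH4, MeOH (1 equiv), Et2O, 0 °C
Reagents that add atoms: none
Why: LiBH4 reduces the exocyclic imide carbonyl to the primary alcohol and releases the auxiliary under non-basic conditions that do not epimerise or conjugate the β,γ-unsaturated centre.

Step 9
Reactants: 16 (S)-5-methyl-2-(prop-1-en-2-yl)hex-5-en-1-ol
Product: 17 (S)-3-(iodomethyl)-2,6-dimethylhepta-1,6-diene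
Conditions: I2, PPh3, imidazole, CH2Cl2, 0 °C → rt
Reagents that add atoms: iodine, II
Why: Appel-type iodination converts the primary alcohol into the iodide by SN2 at CH2, away from the stereocentre and without touching the alkenes.

Step 10
Reactants: 17 (S)-3-(iodomethyl)-2,6-dimethylhepta-1,6-diene; 7 triethylsilyl ether of 6
Product: 19 triethylsilyl ether of (S)-3-{3,5-dimethoxy-4-[(R)-5-methyl-2-(prop-1-en-2-yl)hex-5-en-1-yl]phenoxy}-2-methylbutan-2-ol, via alkylzinc iodide 18 (not isolated)
Conditions: Zn dust (activated with BrCH2CH2Br and Me3SiCl), LiCl, THF, 40 °C; then 7, Pd(OAc)2 (2 mol %), SPhos (4 mol %), THF, 50 °C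
Reagents that add atoms: none
Why: LiCl-assisted zinc insertion gives the primary alkylzinc iodide and a Negishi coupling with the SPhos-ligated palladium catalyst joins it to the di-ortho-methoxy aryl bromide faster than β-hydride elimination; the stereocentre β to zinc is untouched (the descriptor changes from S to R only because the CIP ranking changes).

Step 11
Reactants: 19 triethylsilyl ether of (S)-3-{3,5-dimethoxy-4-[(R)-5-methyl-2-(prop-1-en-2-yl)hex-5-en-1-yl]phenoxy}-2-methylbutan-2-ol
Product: 20 the 2-bromo derivative of 19 (bromine on ring A at C5)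
Conditions: NBS (1.0 equiv), MeCN, −20 → 0 °C, dark
Reagents that add atoms: N-bromosuccinimide, O=C1CCC(=O)N1Br
Why: Electrophilic aromatic bromination of the trialkoxyarene by NBS is far faster than any reaction of NBS with the 1,1-disubstituted alkenes in dry MeCN, and because the free positions C3 and C5 are exchanged by the twofold axis through C1 and C4 a single monobromide should result.

Step 12
Reactants: 20 the 2-bromo derivative of 19
Product: 21 triethylsilyl ether of 2-{(S)-4,6-dimethoxy-5-[(R)-5-methyl-2-(prop-1-en-2-yl)hex-5-en-1-yl]-2,3-dihydrobenzofuran-2-yl}propan-2-ol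
Conditions: Pd(OAc)2 (5 mol %), PCy3·HBF4 (10 mol %), PivOH (30 mol %), Cs2CO3 (1.5 equiv), mesitylene (degassed), 135 °C
Reagents that add atoms: none
Why: Zerovalent palladium (from Pd(OAc)2 and PCy3) inserts into the C5–Br bond, bromide is exchanged for pivalate, and the bound pivalate removes a hydrogen of the CH3 group on the ether carbon by concerted metalation–deprotonation to give a six-membered palladacycle (Pd, C5, C4, O, CH, CH2), from which C(sp2)–C(sp3) reductive elimination forms the C5–CH2 bond. The closest known reaction type is the palladium/pivalate-catalysed intramolecular C(sp3)–H arylation that turns 2-bromoaryl tert-alkyl ethers into 2,2-disubstituted 2,3-dihydrobenzofurans and N-isopropyl-2-haloanilides into 2-methylindolines, the latter showing that a methyl group on a CH carbon is a competent site. Ring B, the five-membered ring, is closed by contraction of the six-membered palladacycle on reductive elimination, formally a 5-exo closure at C5. No stereocentre is made: the (S) centre from lactate is a spectator, because its own C–H is tertiary and could only react through a five-membered palladacycle leading to a four-membered ring, and because its hydrogen is exocyclic to the palladacycle and cannot become syn-coplanar with palladium for β-hydride elimination. The step needs site selectivity among C–H bonds, secured by ring size and by the primary character of the CH3 group (the carbinol methyls would need a seven-membered palladacycle, the C6 methoxy group gives only a five-membered one that cannot eliminate to a stable ring and reverts), with the bulky C(CH3)2OSiEt3 neighbour biasing the ether conformation as a gem-dialkyl group does. It also needs chemoselectivity against Heck insertion and alkoxide chemistry, secured by the meta relation of C1 and C5 (the side-chain alkenes cannot reach the aryl–palladium) and by the TES ether.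

Step 13
Reactants: 22 methyl 3-hydroxybenzoate
Product: 23 methyl 3-(triisopropylsilyloxy)benzoate
Conditions: TIPSCl, imidazole, DMF, rt
Reagents that add atoms: chlorotriisopropylsilane, CC(C)[Si](Cl)(C(C)C)C(C)C
Why: Standard silylation of a phenol; the TIPS ether is chosen because it should survive the magnesium amide, the aryllithium and MgI2 and is removed by fluoride at the end.

Step 14
Reactants: 23 methyl 3-(triisopropylsilyloxy)benzoate
Product: 24 N-methoxy-N-methyl-3-(triisopropylsilyloxy)benzamide
Conditions: MeONHMe·HCl (1.5 equiv), i-PrMgCl (3 equiv), THF, −20 → 0 °C; NH4Cl aq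
Reagents that add atoms: N,O-dimethylhydroxylamine hydrochloride, CNOC.Cl
Why: Direct aminolysis of the ester by the magnesium amide of N,O-dimethylhydroxylamine (made in the flask with i-PrMgCl) gives the Weinreb amide, which resists further addition.

Step 15
Reactants: 21 triethylsilyl ether of 2-{(S)-4,6-dimethoxy-5-[(R)-5-methyl-2-(prop-1-en-2-yl)hex-5-en-1-yl]-2,3-dihydrobenzofuran-2-yl}propan-2-ol; 24 N-methoxy-N-methyl-3-(triisopropylsilyloxy)benzamide
Product: 27 {(S)-4,6-dimethoxy-5-[(R)-5-methyl-2-(prop-1-en-2-yl)hex-5-en-1-yl]-2-[2-(triethylsilyloxy)propan-2-yl]-2,3-dihydrobenzofuran-7-yl}[3-(triisopropylsilyloxy)phenyl]methanone, via aryllithium 25 (not isolated), via tetrahedral lithium adduct 26 (not isolated)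
Conditions: n-BuLi, TMEDA, THF, −78 → −20 °C; then 24, −78 → 0 °C; NH4Cl aq
Reagents that add atoms: none
Why: Directed ortho-metalation at the only arene C–H left on ring A, flanked by the methoxy oxygen and the ring B oxygen (the position at which 2,3-dihydrobenzofurans lithiate), followed by acylation with the Weinreb amide, whose chelated tetrahedral adduct collapses to the diaryl ketone only on work-up.

Step 16
Reactants: 27 the 4,6-dimethoxy ketone
Product: 28 {(S)-6-hydroxy-4-methoxy-5-[(R)-5-methyl-2-(prop-1-en-2-yl)hex-5-en-1-yl]-2-[2-(triethylsilyloxy)propan-2-yl]-2,3-dihydrobenzofuran-7-yl}[3-(triisopropylsilyloxy)phenyl]methanone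
Conditions: MgI2·OEt2 (3 equiv), toluene/Et2O, 60 °C; NH4Cl aq
Reagents that add atoms: none
Why: Chelation-controlled demethylation: magnesium bound between the ketone oxygen and the ortho methoxy oxygen activates that methyl group for SN2 attack by iodide, whereas the other methoxy group (para, no chelate) and the ring B oxygen (ortho, but on a hindered secondary carbon) are left, and the mild Lewis acid should spare alkenes and silyl ethers.

Step 17
Reactants: 28 the 6-hydroxy-4-methoxy ketone
Product: 29 (3-hydroxyphenyl){(S)-6-hydroxy-2-(2-hydroxypropan-2-yl)-4-methoxy-5-[(R)-5-methyl-2-(prop-1-en-2-yl)hex-5-en-1-yl]-2,3-dihydrobenzofuran-7-yl}methanone (target)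
Conditions: Bu4NF (3 equiv), THF, 0 °C → rt; NH4Cl aq
Reagents that add atoms: none
Why: Fluoride cleaves the aryl TIPS ether and the tertiary TES ether in one operation, and nothing else in the molecule is sensitive to Bu4NF.

**Compound list**

1 | 2-bromo-1,3-dimethoxybenzene | COc1cccc(OC)c1Br | starting material
2 | 2-(4-bromo-3,5-dimethoxyphenyl)-4,4,5,5-tetramethyl-1,3,2-dioxaborolane | COc1cc(B2OC(C)(C)C(C)(C)O2)cc(OC)c1Br | intermediate (not isolated)
3 | 4-bromo-3,5-dimethoxyphenol | COc1cc(O)cc(OC)c1Br | intermediate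
4 | ethyl (R)-2-hydroxypropanoate (ethyl D-lactate) | CCOC(=O)[C@@H](C)O | starting material
5 | ethyl (S)-2-(4-bromo-3,5-dimethoxyphenoxy)propanoate | CCOC(=O)[C@H](C)Oc1cc(OC)c(Br)c(OC)c1 | intermediate
6 | (S)-3-(4-bromo-3,5-dimethoxyphenoxy)-2-methylbutan-2-ol | C[C@@H](C(C)(C)O)Oc1cc(OC)c(Br)c(OC)c1 | intermediate
7 | {[(S)-3-(4-bromo-3,5-dimethoxyphenoxy)-2-methylbutan-2-yl]oxy}triethylsilane | C[C@@H](C(C)(C)O[Si](CC)(CC)CC)Oc1cc(OC)c(Br)c(OC)c1 | intermediate
8 | (S)-4-benzyloxazolidin-2-one | O=C1OC[C@H](Cc2ccccc2)N1 | starting material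
9 | 3-methylbut-2-enoyl chloride | CC(C)=CC(=O)Cl | starting material
10 | N-lithio-(S)-4-benzyloxazolidin-2-one | [Li]N1[C@@H](Cc2ccccc2)COC1=O | intermediate (not isolated)
11 | (S)-4-benzyl-3-(3-methylbut-2-enoyl)oxazolidin-2-one | CC(C)=CC(=O)N1[C@@H](Cc2ccccc2)COC1=O | intermediate
12 | 3-methylbut-3-en-1-ol | C=C(C)CCO | starting material
13 | 3-methylbut-3-en-1-yl trifluoromethanesulfonate | C=C(C)CCOS(=O)(=O)C(F)(F)F | intermediate
14 | sodium (Z)-dienolate of 11 (O cis to the isopropenyl carbon) | C=C(C)/C=C(\[O-])N1[C@@H](Cc2ccccc2)COC1=O.[Na+] | intermediate (not isolated)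
15 | (S)-4-benzyl-3-[(S)-5-methyl-2-(prop-1-en-2-yl)hex-5-enoyl]oxazolidin-2-one | C=C(C)CC[C@H](C(=O)N1[C@@H](Cc2ccccc2)COC1=O)C(=C)C | intermediate
16 | (S)-5-methyl-2-(prop-1-en-2-yl)hex-5-en-1-ol | C=C(C)CC[C@H](CO)C(=C)C | intermediate
17 | (S)-3-(iodomethyl)-2,6-dimethylhepta-1,6-diene | C=C(C)CC[C@H](CI)C(=C)C | intermediate
18 | [(S)-5-methyl-2-(prop-1-en-2-yl)hex-5-en-1-yl]zinc iodide | C=C(C)CC[C@H](C[Zn]I)C(=C)C | intermediate (not isolated)
19 | {[(S)-3-{3,5-dimethoxy-4-[(R)-5-methyl-2-(prop-1-en-2-yl)hex-5-en-1-yl]phenoxy}-2-methylbutan-2-yl]oxy}triethylsilane | C=C(C)CC[C@H](Cc1c(OC)cc(O[C@@H](C)C(C)(C)O[Si](CC)(CC)CC)cc1OC)C(=C)C | intermediate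
20 | {[(S)-3-{2-bromo-3,5-dimethoxy-4-[(R)-5-methyl-2-(prop-1-en-2-yl)hex-5-en-1-yl]phenoxy}-2-methylbutan-2-yl]oxy}triethylsilane | C=C(C)CC[C@H](Cc1c(OC)cc(O[C@@H](C)C(C)(C)O[Si](CC)(CC)CC)c(Br)c1OC)C(=C)C | intermediate
21 | {[2-{(S)-4,6-dimethoxy-5-[(R)-5-methyl-2-(prop-1-en-2-yl)hex-5-en-1-yl]-2,3-dihydrobenzofuran-2-yl}propan-2-yl]oxy}triethylsilane | C=C(C)CC[C@H](Cc1c(OC)cc2c(c1OC)C[C@@H](C(C)(C)O[Si](CC)(CC)CC)O2)C(=C)C | intermediate
22 | methyl 3-hydroxybenzoate | COC(=O)c1cccc(O)c1 | starting material
23 | methyl 3-(triisopropylsilyloxy)benzoate | COC(=O)c1cccc(O[Si](C(C)C)(C(C)C)C(C)C)c1 | intermediate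
24 | N-methoxy-N-methyl-3-(triisopropylsilyloxy)benzamide | CON(C)C(=O)c1cccc(O[Si](C(C)C)(C(C)C)C(C)C)c1 | intermediate
25 | 7-lithio derivative of 21 (lithium on ring A at C3) | C=C(C)CC[C@H](Cc1c(OC)c([Li])c2c(c1OC)C[C@@H](C(C)(C)O[Si](CC)(CC)CC)O2)C(=C)C | intermediate (not isolated)
26 | lithium alkoxide of the N-methoxy-N-methyl hemiaminal from 25 and 24 (either configuration at the new carbon) | C=C(C)CC[C@H](Cc1c(OC)c(C(O[Li])(N(C)OC)c3cccc(O[Si](C(C)C)(C(C)C)C(C)C)c3)c2c(c1OC)C[C@@H](C(C)(C)O[Si](CC)(CC)CC)O2)C(=C)C | intermediate (not isolated)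
27 | {(S)-4,6-dimethoxy-5-[(R)-5-methyl-2-(prop-1-en-2-yl)hex-5-en-1-yl]-2-[2-(triethylsilyloxy)propan-2-yl]-2,3-dihydrobenzofuran-7-yl}[3-(triisopropylsilyloxy)phenyl]methanone | C=C(C)CC[C@H](Cc1c(OC)c(C(=O)c3cccc(O[Si](C(C)C)(C(C)C)C(C)C)c3)c2c(c1OC)C[C@@H](C(C)(C)O[Si](CC)(CC)CC)O2)C(=C)C | intermediate
28 | {(S)-6-hydroxy-4-methoxy-5-[(R)-5-methyl-2-(prop-1-en-2-yl)hex-5-en-1-yl]-2-[2-(triethylsilyloxy)propan-2-yl]-2,3-dihydrobenzofuran-7-yl}[3-(triisopropylsilyloxy)phenyl]methanone | C=C(C)CC[C@H](Cc1c(O)c(C(=O)c3cccc(O[Si](C(C)C)(C(C)C)C(C)C)c3)c2c(c1OC)C[C@@H](C(C)(C)O[Si](CC)(CC)CC)O2)C(=C)C | intermediate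
29 | (3-hydroxyphenyl){(S)-6-hydroxy-2-(2-hydroxypropan-2-yl)-4-methoxy-5-[(R)-5-methyl-2-(prop-1-en-2-yl)hex-5-en-1-yl]-2,3-dihydrobenzofuran-7-yl}methanone | C=C(C)CC[C@H](Cc1c(O)c(C(=O)c2cccc(O)c2)c2c(c1OC)C[C@@H](C(C)(C)O)O2)C(=C)C | target

**Step count and risks**

Total steps: 17. Longest linear sequence: 10 steps (1, 2, 3, 4, 10, 11, 12, 15, 16, 17); the side-chain branch (5, 7, 8, 9, then 10, 11, 12, 15, 16, 17) is equally long.

The three steps most likely to fail:

Step 12. The methyl C–H cleavage may be too slow, because the ether carbon is tertiary and not quaternary as in the closest precedent; the aryl–palladium intermediate could then be lost to hydrodebromination (through reversible activation of the neighbouring methoxy C–H) or to β-hydride loss. The fallback builds ring B by the classical O–C closure and couples the side chain afterwards. It sets out from phenol 3: C-prenylation of the phenoxide at one of its two equivalent ortho positions (NaH, 1-bromo-3-methylbut-2-ene, toluene) should give 4-bromo-3,5-dimethoxy-2-(3-methylbut-2-en-1-yl)phenol F1. Silylation (TBSCl, imidazole) gives tert-butyl[4-bromo-3,5-dimethoxy-2-(3-methylbut-2-en-1-yl)phenoxy]dimethylsilane F2. Shi epoxidation (D-fructose-derived ketone, Oxone (2KHSO5·KHSO4·K2SO4), K2CO3) gives tert-butyl{4-bromo-2-[((R)-3,3-dimethyloxiran-2-yl)methyl]-3,5-dimethoxyphenoxy}dimethylsilane F3. Bu4NF then frees the phenoxide, which opens the epoxide 5-exo-tet with inversion to 2-[(S)-5-bromo-4,6-dimethoxy-2,3-dihydrobenzofuran-2-yl]propan-2-ol F4. TESOTf and 2,6-lutidine give its triethylsilyl ether F5, and Negishi coupling of F5 with alkylzinc iodide 18 under the conditions of step 10 comes back to the route at 21.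

Step 7. C-alkylation of the stabilised dienolate by a non-activated primary electrophile may be slow, so that O-alkylation, ionisation or elimination of the homoallylic triflate, or breakdown of the enolate can compete. The fallback replaces alkylation by conjugate addition. It sets out from imide 11: the titanium enolate (TiCl4, i-Pr2NEt, CH2Cl2, −78 → 0 °C) should add to methyl vinyl ketone on the same face to give (S)-4-benzyl-3-[(S)-5-oxo-2-(prop-1-en-2-yl)hexanoyl]oxazolidin-2-one F6. Non-basic Lombardo methylenation of the ketone (Zn, CH2Br2, TiCl4) comes back to the route at 15.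

Step 15. Metalation may not stay at the arene C–H (deprotonation at the benzylic CH2 of ring B with ring opening, or at allylic positions), or the hindered aryllithium may add sluggishly to the amide. The fallback uses halogen–metal exchange and an aldehyde instead. It sets out from 21: NBS brominates the single free arene position to give the 7-bromo derivative of 21 F7. Weinreb amide 24 is reduced (i-Bu2AlH, THF, −78 °C) to 3-(triisopropylsilyloxy)benzaldehyde F8. Bromine–lithium exchange on F7 (n-BuLi, THF, −78 °C) and addition to F8 give the diarylmethanol F9, and Dess–Martin oxidation comes back to the route at 27.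

**Further compounds**

F1 | step 12 | 4-bromo-3,5-dimethoxy-2-(3-methylbut-2-en-1-yl)phenol | COc1cc(O)c(CC=C(C)C)c(OC)c1Br
F2 | step 12 | tert-butyl[4-bromo-3,5-dimethoxy-2-(3-methylbut-2-en-1-yl)phenoxy]dimethylsilane | COc1cc(O[Si](C)(C)C(C)(C)C)c(CC=C(C)C)c(OC)c1Br
F3 | step 12 | tert-butyl{4-bromo-2-[((R)-3,3-dimethyloxiran-2-yl)methyl]-3,5-dimethoxyphenoxy}dimethylsilane | COc1cc(O[Si](C)(C)C(C)(C)C)c(C[C@H]2OC2(C)C)c(OC)c1Br
F4 | step 12 | 2-[(S)-5-bromo-4,6-dimethoxy-2,3-dihydrobenzofuran-2-yl]propan-2-ol | COc1cc2c(c(OC)c1Br)C[C@@H](C(C)(C)O)O2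
F5 | step 12 | {[2-((S)-5-bromo-4,6-dimethoxy-2,3-dihydrobenzofuran-2-yl)propan-2-yl]oxy}triethylsilane | COc1cc2c(c(OC)c1Br)C[C@@H](C(C)(C)O[Si](CC)(CC)CC)O2
F6 | step 7 | (S)-4-benzyl-3-[(S)-5-oxo-2-(prop-1-en-2-yl)hexanoyl]oxazolidin-2-one | CC(=O)CC[C@H](C(=O)N1[C@@H](Cc2ccccc2)COC1=O)C(=C)C
F7 | step 15 | {[2-{(S)-7-bromo-4,6-dimethoxy-5-[(R)-5-methyl-2-(prop-1-en-2-yl)hex-5-en-1-yl]-2,3-dihydrobenzofuran-2-yl}propan-2-yl]oxy}triethylsilane | C=C(C)CC[C@H](Cc1c(OC)c(Br)c2c(c1OC)C[C@@H](C(C)(C)O[Si](CC)(CC)CC)O2)C(=C)C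
F8 | step 15 | 3-(triisopropylsilyloxy)benzaldehyde | O=Cc1cccc(O[Si](C(C)C)(C(C)C)C(C)C)c1
F9 | step 15 | {(S)-4,6-dimethoxy-5-[(R)-5-methyl-2-(prop-1-en-2-yl)hex-5-en-1-yl]-2-[2-(triethylsilyloxy)propan-2-yl]-2,3-dihydrobenzofuran-7-yl}[3-(triisopropylsilyloxy)phenyl]methanol (either carbinol configuration) | C=C(C)CC[C@H](Cc1c(OC)c(C(O)c3cccc(O[Si](C(C)C)(C(C)C)C(C)C)c3)c2c(c1OC)C[C@@H](C(C)(C)O[Si](CC)(CC)CC)O2)C(=C)C
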